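## Retrosynthetic overview

1. Enabling feature: the only ring, the 2,5-dihydroxy-1,4-benzoquinone, is the bis-enol of a cyclohexane-1,2,4,5-tetraone. Two vicinal dicarbonyl pairs (C1–C2 and C4–C5) alternate with the two alkyl-bearing carbons C3 (methyl) and C6 (nonadecenyl), and each of these lies between two carbonyl-level carbons, so C2–C3 and C6–C1 are both Claisen retrons.
2. Key disconnection: both bonds are cut at once, giving the acyclic 1,2-diketone (E)-tetracos-19-ene-3,4-dione (C3–C4–C5–C6, with methyl and chain already on the carbons that become para) and diethyl oxalate (C1–C2). The forward double Claisen annulation closes the ring last, at the final oxidation level and without protecting groups.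
3. The diketone is cut at its two acyl–alkyl bonds into 1,4-dimethylpiperazine-2,3-dione (an oxalyl dication equivalent) and two Grignard reagents, (E)-icos-15-enyl and ethyl.
4. The C20 chain comes from hex-1-yne and 14-bromotetradecan-1-ol; the E double bond is set by dissolving-metal reduction of the alkyne.
5. Ring order: there is one ring. Its six atoms come from four simple components (two Grignard carbons, an oxalic diamide, an oxalic diester) and it is closed in step 5.

Key step: step 5

Remark: 14-bromotetradecan-1-ol and 1,4-dimethylpiperazine-2,3-dione are taken as catalogue compounds; the two enol tautomers of the target ring are degenerate and describe the same compound.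

## Route

Step 1
Reactants: 1 hex-1-yne; 2 14-bromotetradecan-1-ol
Product: 6 icos-15-yn-1-ol, via lithium hex-1-yn-1-ide 3 (not isolated), via lithium 14-bromotetradecan-1-olate 4 (not isolated), via lithium icos-15-yn-1-olate 5 (not isolated)
Conditions: 1 (2.4 equiv), n-BuLi (2.3 equiv), THF, −78 to 0 °C; then 2, DMPU, 0 °C to rt; 1 M HCl work-up
Reagents that add atoms: none
Why: SN2 alkylation of a lithium acetylide by a primary alkyl bromide in THF/DMPU; the hydroxyl group is carried through as its lithium alkoxide, which is a much poorer nucleophile than the acetylide under these conditions.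

Step 2
Reactants: 6 icos-15-yn-1-ol
Product: 8 (15E)-icos-15-en-1-ol, via lithium (E)-icos-15-en-1-olate 7 (not isolated)
Conditions: Li (6 equiv), NH3(l)/THF, −33 °C; then solid NH4Cl
Reagents that add atoms: none
Why: Dissolving-metal (Birch-type) reduction of an internal alkyne: the vinyl radical and vinyl anion intermediates adopt the trans geometry before protonation, which sets the E double bond, and neither the isolated alkene formed nor the alkoxide is reduced further.

Step 3
Reactants: 8 (15E)-icos-15-en-1-ol
Product: 9 (5E)-20-bromoicos-5-ene
Conditions: CBr4, PPh3, CH2Cl2, 0 °C to rt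
Reagents that add atoms: tetrabromomethane, BrC(Br)(Br)Br
Why: Appel reaction: the alkoxyphosphonium ion is displaced by bromide in an SN2 step at the primary carbon, and the isolated E alkene is inert to these neutral conditions.

Step 4
Reactants: 9 (5E)-20-bromoicos-5-ene; 10 1,4-dimethylpiperazine-2,3-dione; 11 ethylmagnesium bromide
Product: 15 (19E)-tetracos-19-ene-3,4-dione, via icosenylmagnesium bromide 12 (not isolated), via magnesium mono-adduct 13 (not isolated), via magnesium bis-adduct 14 (not isolated)
Conditions: Mg, THF, rt to 40 °C; the Grignard solution added to 10 (1.3 equiv), THF, −78 to −20 °C; then 11 (3 equiv), −20 °C to rt; cold 1 M HCl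
Reagents that add atoms: none
Why: Grignard formation and two successive nucleophilic additions to the cyclic oxalic diamide: each addition stops at a magnesium hemiaminal alkoxide that cannot collapse before the acidic quench (the same tetrahedral-intermediate control as in a Weinreb ketone synthesis, known for this reagent with two different organometallic reagents), so no carbonyl is attacked twice and the unsymmetrical 1,2-diketone is released only on hydrolysis, with the E alkene untouched.

Step 5
Reactants: 15 (19E)-tetracos-19-ene-3,4-dione; 16 diethyl oxalate
Product: 20 2,5-dihydroxy-3-methyl-6-[(14E)-nonadec-14-en-1-yl]cyclohexa-2,5-diene-1,4-dione, via open-chain oxalyl adduct 17 (not isolated), via isomeric oxalyl adduct 18 (not isolated), via dipotassium quinone diolate 19 (not isolated)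
Conditions: 16 (2 equiv), t-BuOK (3.5 equiv), THF, 0 °C, slow addition of 15; then 50 °C; 1 M HCl
Reagents that add atoms: none
Why: Proposed new method: a double Claisen condensation between a 1,2-diketone and an oxalic diester, in which the potassium enolate of one α-methylene of 15 C-acylates non-enolisable 16 (giving 17 or 18), the enolate of the other α-methylene then attacks the remaining ester carbonyl and expels ethoxide, and the cyclohexane-1,2,4,5-tetraone so formed is deprotonated twice to the dianion 19; the closest known reaction types are the alkoxide-mediated double Claisen condensation of dialkyl ketones with diethyl oxalate that gives cyclopentane-1,2,4-triones and the classical head-to-tail double Claisen ring closure of 2-oxo ester units that gives symmetrical 3,6-dialkyl-2,5-dihydroxybenzoquinones. The ring closes in the 6-(enolexo)-exo-trig mode of a Dieckmann condensation, so that C2–C3 and C6–C1 are both made in one operation. No stereocentre is formed, and the isolated E double bond has no acidifying neighbour and should neither migrate nor isomerise under alkoxide. The step needs cross-condensation over self-aldol reaction of 15 and C- over O-acylation: slow addition of 15 to base and excess 16 keeps the diketone dilute beside the only ester electrophile, O-acylated or lactone by-products are reopened by the liberated ethoxide, and every reversible pathway drains into 19, a strongly stabilised doubly vinylogous carboxylate. Regiochemistry cannot go wrong, because the diketone already holds methyl and chain on the two carbons that become para and either order of acylation leads to the same ring. Acidification then gives 20 directly, at the correct oxidation level and with nothing to deprotect.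

## Compound list

1 | hex-1-yne | CCCCC#C | starting material
2 | 14-bromotetradecan-1-ol | OCCCCCCCCCCCCCCBr | starting material
3 | lithium hex-1-yn-1-ide | CCCCC#C[Li] | intermediate (not isolated)
4 | lithium 14-bromotetradecan-1-olate | [Li+].[O-]CCCCCCCCCCCCCCBr | intermediate (not isolated)
5 | lithium icos-15-yn-1-olate | [Li+].[O-]CCCCCCCCCCCCCCC#CCCCC | intermediate (not isolated)
6 | icos-15-yn-1-ol | CCCCC#CCCCCCCCCCCCCCCO | intermediate
7 | lithium (15E)-icos-15-en-1-olate | [Li+].[O-]CCCCCCCCCCCCCC/C=C/CCCC | intermediate (not isolated)
8 | (15E)-icos-15-en-1-ol | CCCC/C=C/CCCCCCCCCCCCCCO | intermediate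
9 | (5E)-20-bromoicos-5-ene | CCCC/C=C/CCCCCCCCCCCCCCBr | intermediate
10 | 1,4-dimethylpiperazine-2,3-dione | CN1CCN(C)C(=O)C1=O | starting material
11 | ethylmagnesium bromide | CC[Mg]Br | starting material
12 | [(15E)-icos-15-en-1-yl]magnesium bromide | CCCC/C=C/CCCCCCCCCCCCCC[Mg]Br | intermediate (not isolated)
13 | bromomagnesium alkoxide of 3-hydroxy-3-[(15E)-icos-15-en-1-yl]-1,4-dimethylpiperazin-2-one (racemic at C3) | CCCC/C=C/CCCCCCCCCCCCCCC1(O[Mg]Br)N(C)CCN(C)C1=O | intermediate (not isolated)
14 | bis(bromomagnesium) dialkoxide of 2-ethyl-3-[(15E)-icos-15-en-1-yl]-1,4-dimethylpiperazine-2,3-diol (mixture of diastereomers; both centres are lost on hydrolysis) | CCCC/C=C/CCCCCCCCCCCCCCC1(O[Mg]Br)N(C)CCN(C)C1(CC)O[Mg]Br | intermediate (not isolated)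
15 | (19E)-tetracos-19-ene-3,4-dione | CCCC/C=C/CCCCCCCCCCCCCCC(=O)C(=O)CC | intermediate
16 | diethyl oxalate | CCOC(=O)C(=O)OCC | starting material
17 | ethyl 3-[(14E)-nonadec-14-en-1-yl]-2,4,5-trioxoheptanoate (racemic, drawn in the keto form; present as its potassium enolate) | CCCC/C=C/CCCCCCCCCCCCCC(C(=O)C(=O)CC)C(=O)C(=O)OCC | intermediate (not isolated)
18 | ethyl (20E)-3-methyl-2,4,5-trioxopentacos-20-enoate (racemic, drawn in the keto form; present as its potassium enolate) | CCCC/C=C/CCCCCCCCCCCCCCC(=O)C(=O)C(C)C(=O)C(=O)OCC | intermediate (not isolated)
19 | dipotassium 3-methyl-6-[(14E)-nonadec-14-en-1-yl]-1,4-dioxocyclohexa-2,5-diene-2,5-diolate | CCCC/C=C/CCCCCCCCCCCCCC1=C([O-])C(=O)C(C)=C([O-])C1=O.[K+].[K+] | intermediate (not isolated)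
20 | 2,5-dihydroxy-3-methyl-6-[(14E)-nonadec-14-en-1-yl]cyclohexa-2,5-diene-1,4-dione | CCCC/C=C/CCCCCCCCCCCCCC1=C(O)C(=O)C(C)=C(O)C1=O | target

## Step count and risks

Total step count: 5. Longest linear sequence: 5 steps (from 1 or 2 to 20).

Steps most likely to fail:

First, step 5 (the labelled step). The self-aldol condensation of the 1,2-diketone may outrun C-oxalylation, or the sequence may stall after the first acylation if the second enolisation is too slow. The fallback uses known chemistry and gives up the ring closure in favour of radical alkylation of a bought hydroxyquinone. It sets out from 8, which is oxidised (TEMPO, PhI(OAc)2, MeCN/H2O) to (15E)-icos-15-enoic acid F1. F1 with DCC and ethereal H2O2 gives bis[(15E)-icos-15-enoyl] peroxide F2. Thermolysis of F2 in acetic acid at about 95 °C with excess commercial 2,5-dihydroxy-1,4-benzoquinone should deliver, by decarboxylation to the nonadec-14-enyl radical and radical substitution at a free ring position, 2,5-dihydroxy-3-[(14E)-nonadec-14-en-1-yl]cyclohexa-2,5-diene-1,4-dione F3. A second peroxide alkylation of F3 with diacetyl peroxide (methyl radical; commercial dilute solution) at the only free ring position comes back to the route at 20.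

Second, step 4. The long-chain Grignard reagent may add twice to the diamide, or the first tetrahedral adduct may collapse early so that ethylmagnesium bromide adds to the liberated ketone. The fallback replaces the oxalyl dication equivalent by acyl-anion (umpolung) chemistry and sets out from 9. Alkylation of 2-lithio-1,3-dithiane (1,3-dithiane, n-BuLi, THF, −30 °C to rt) gives 2-[(15E)-icos-15-en-1-yl]-1,3-dithiane F4. A second lithiation (n-BuLi, THF, −20 °C) and acylation with N-methoxy-N-methylpropanamide gives 1-{2-[(15E)-icos-15-en-1-yl]-1,3-dithian-2-yl}propan-1-one F5. Dethioacetalisation (MeI, CaCO3, aqueous MeCN, 40 °C) comes back to the route at 15.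

Third, step 1. The unprotected alkoxide may cause competing O-alkylation (ether oligomers) and E2 elimination, or aggregation may slow the SN2 step. The fallback masks the hydroxyl group and sets out from 2. Treatment with 3,4-dihydro-2H-pyran and PPTS in CH2Cl2 gives 2-[(14-bromotetradecyl)oxy]oxane F6. Alkylation of 3 (1.3 equiv) with F6 in THF/DMPU gives 2-(icos-15-yn-1-yloxy)oxane F7. Methanolysis (PPTS, MeOH, 50 °C) comes back to the route at 6.

## Further compounds

F1 | step 5 | (15E)-icos-15-enoic acid | CCCC/C=C/CCCCCCCCCCCCCC(=O)O
F2 | step 5 | bis[(15E)-icos-15-enoyl] peroxide | CCCC/C=C/CCCCCCCCCCCCCC(=O)OOC(=O)CCCCCCCCCCCCC/C=C/CCCC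
F3 | step 5 | 2,5-dihydroxy-3-[(14E)-nonadec-14-en-1-yl]cyclohexa-2,5-diene-1,4-dione | CCCC/C=C/CCCCCCCCCCCCCC1=C(O)C(=O)C=C(O)C1=O
F4 | step 4 | 2-[(15E)-icos-15-en-1-yl]-1,3-dithiane | CCCC/C=C/CCCCCCCCCCCCCCC1SCCCS1
F5 | step 4 | 1-{2-[(15E)-icos-15-en-1-yl]-1,3-dithian-2-yl}propan-1-one | CCCC/C=C/CCCCCCCCCCCCCCC1(C(=O)CC)SCCCS1
F6 | step 1 | 2-[(14-bromotetradecyl)oxy]oxane (racemic) | BrCCCCCCCCCCCCCCOC1CCCCO1
F7 | step 1 | 2-(icos-15-yn-1-yloxy)oxane (racemic) | CCCCC#CCCCCCCCCCCCCCCOC1CCCCO1
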